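In units of per minute, one number tells how far a flask with equal charges of first and second end groups has aged, provided the fraction left is followed and not the fraction made.

| setting | ochre | grey | amber | autumn | winter | midnight | noon |
|---|---|---|---|---|---|---|---|
| first end groups | 0.25 M | 0.12 M | 0.50 M | 0.25 M | 0.25 M | 0.25 M | 0.25 M (fed, over 2.5 min) |
| second end groups | 0.25 M | 0.25 M | 0.25 M | 0.250 M | 0.250 M (fed, over 2.5 min) | 0.250 M (fed, over 40 s) | 0.250 M |
| temperature | 20 °C | 31 °C | 20 °C | 25 °C |  | 25 °C | 25 °C |
| remark | run made earlier | run made earlier | run made earlier | everything together at the start | the addition at −15 °C, then warmed to 25 °C; the feed brings no volume worth counting | all else is in the flask from the start; the feed brings no volume worth counting | all else is in the flask from the start; the feed brings no volume worth counting |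
| time |  |  |  | 4.0 min | 4.0 min | 4.0 min | 4.0 min |

| run | time / min | links / % | first end groups / % |
|---|---|---|---|
| ochre | 0.500 | 24.3 | 72.2 |
| ochre | 1.33 | 34.7 | 49.4 |
| ochre | 2.50 | 28.2 | 34.5 |
| ochre | 4.00 | 18.7 | 22.3 |
| grey | 0.250 | 23.8 | 71.3 |
| grey | 0.667 | 31.9 | 43.5 |
| grey | 1.33 | 25.3 | 21.1 |
| grey | 3.00 | 4.9 | 6.2 |
| amber | 0.833 | 24.6 | 68.9 |
| amber | 1.50 | 25.0 | 60.5 |
| amber | 2.50 | 14.9 | 53.4 |
| amber | 3.00 | 12.7 | 52.0 |

(readings scatter by 1 percentage point)

- the best flask by amount of links, in percent of the first end groups charged; "all alike" if 1.5 percentage points covers them all (autumn / winter / midnight / noon / all alike)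
- amount of links at the end, in percent of the first end groups charged, autumn
- amount of links at the end, in percent of the first end groups charged, winter
- amount of links at the end, in percent of the first end groups charged, midnight
- amount of links at the end, in percent of the first end groups charged, noon

- what was read earlier has a scatter of 1 percentage point, one standard deviation

If the loss is first order in each group, then with equal charges the reciprocal of the fraction of first end groups left climbs in a straight line from one. The ochre run has equal charges, and its 34.5% left at 2.50 min gives a pace of 0.759 min⁻¹ at 20 °C. One reading could hide a curve, but the ochre reading at 1.33 min gives 0.770 min⁻¹. The grey run has unequal charges, so its reading at 0.667 min goes through the integrated law for unequal charges; scaled to 0.25 M, it gives 1.49 min⁻¹ at 31 °C. The flasks' 25 °C lies near the middle of those temperatures on a reciprocal scale, so the geometric mean serves: 1.06 min⁻¹, the pace of the reciprocal.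

A feed bends that line, so a steady feed is counted, roughly, as losing half its duration. Winter's cold feed is counted as lost entirely, with warming taken as instant. The cold stage is not free, since the forecast puts its conversion near 7%, but starting the reciprocal there gives 37.5% left, against 38.5% with no cold conversion.

A fraction left is not an amount of links, for the ochre run has reacted 77.7% at 4.00 min and reads 18.7% links. Its highest link reading, however, comes with 49.4% left, and the highest in the warmer grey run with 43.5% left; winter's reckoned fraction is lower than both. My reckoning therefore places all four flasks past the peak, where more left should mean more links.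

| flask | time counted | first end groups left, own reckoning | links, forecast |
|---|---|---|---|
| autumn | 4.0 min | 19.1% | 9% |
| winter | 1.50 min | 37.5% | 26.7% |
| midnight | 3.67 min | 20.4% | 10.5% |
| noon | 2.75 min | 25.5% | 16% |

The forecast chooses winter: “Links decay faster than they form late on, so the best flask forms them late”.

    first end groups + second end groups → links + by-product (k = 0.0699 M⁻¹ s⁻¹, Ea = 40.0 kJ mol⁻¹)
    links + by-product → side product (k = 0.0353 M⁻¹ s⁻¹, Ea = 42.0 kJ mol⁻¹)
    links → over-reaction product (k = 0.0111 s⁻¹, Ea = 87.0 kJ mol⁻¹)
    (constants at 25 °C)

The flasks give 7.99% links in autumn, 26.3% in winter, 9.48% in midnight and 15.4% in noon, so winter stands first, and winter keeps 37% of its first end groups against 37.5% reckoned. Winter left until 10 min has 7.50 min after warming, so the same pace leaves 11.1%; that flask holds 11.1% of first end groups, and its links stand at 1.87%, less than autumn's at 4.0 min.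

The numbers in the tables are simulated for an exercise; scatter was added.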